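**Plan**
1. Retrosynthesis: the C15 ketone, the C4=CH2 unit and the C3–O–C9 lactone bond are taken back to a C15 silyl ether, a C4 acetyl group and a tert-butyl ester. The C9–C10 bond of ring B (C5–C10) is then cut: it joins the oxygen-bearing C9 of the bicyclo[2.2.2]octane (C8, C9, C11–C16) to quaternary C10, which lies β to C4 once C4 is a carbonyl, i.e. the bond a C9 ketyl makes with an enone.
2. The enone chain is cut at C10–C1 (Negishi coupling of a (Z)-enol triflate with a zinc homoenolate) and at C5–C6 (alkylation of pentane-2,4-dione). The bicyclic ketone is cut at C8–C14 and C12–C13 (Diels–Alder reaction of an o-quinone monoketal with a vinyl ether).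
3. Forward: creosol → 2-(2-chloroethyl)phenol → bicyclo[2.2.2]octenone (steps 1–7) → C14 acetate, then C15–O and C16=CH2 by a singlet-oxygen ene reaction (steps 8–11) → enone side chain (steps 12–14) → ring B (step 15) → lactone, isopropenyl group, enone (steps 16–19).
4. Stereochemistry: C8, C12 and C14 come from the ortho/endo cycloaddition, their absolute sense from a removable (S)-1-arylethyl ether (separation of diastereomers). C15 comes from ene attack anti to the C14 acetate; C9, C10 and C5 are set in the key step.

Key step: step 15

Assumption: atisane numbers are used for all intermediates (bridgeheads C8 and C12; bridges C9–C11, C14–C13, C15–C16; seen from C7 along C8→C12 these bridges follow clockwise, and "syn to a bridge" means pointing toward it), and the two endo cycloadducts of step 6 are taken to be separable by chromatography.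

**Step 1**
Reactants: 1 2-methoxy-4-methylphenol (creosol)
Product: 2 2-methoxy-1-(methoxymethoxy)-4-methylbenzene
Conditions: NaH, MOMCl, THF, 0 °C → rt
Reagents that add atoms: chloromethyl methyl ether, COCCl
Why: Williamson-type O-alkylation of the phenoxide; the MOM acetal protects the phenol and is the directing group for step 2.

**Step 2**
Reactants: 2 2-methoxy-1-(methoxymethoxy)-4-methylbenzene; 3 oxirane
Product: 5 2-[3-methoxy-2-(methoxymethoxy)-5-methylphenyl]ethan-1-ol, via aryllithium 4 (not isolated)
Conditions: n-BuLi, TMEDA, THF, 0 °C; then 3, −78 °C → rt; H2O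
Reagents that add atoms: none
Why: Directed ortho-metalation, in which the MOM ether (a stronger director than OMe) sends lithium to the only free ortho position, followed by ring opening of oxirane by the aryllithium, which installs C7 and C6.

**Step 3**
Reactants: 5 2-[3-methoxy-2-(methoxymethoxy)-5-methylphenyl]ethan-1-ol
Product: 6 1-(2-chloroethyl)-3-methoxy-2-(methoxymethoxy)-5-methylbenzene
Conditions: PPh3, CCl4, CH2Cl2, 40 °C
Reagents that add atoms: carbon tetrachloride, ClC(Cl)(Cl)Cl
Why: Appel reaction of a primary alcohol under neutral conditions that leave the MOM acetal intact; the chloride is inert in steps 4–11 and is the C6 electrophile in step 12.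

**Step 4**
Reactants: 6 1-(2-chloroethyl)-3-methoxy-2-(methoxymethoxy)-5-methylbenzene
Product: 7 2-(2-chloroethyl)-6-methoxy-4-methylphenol
Conditions: HCl (cat.), MeOH, 40 °C
Reagents that add atoms: none
Why: Acid-catalysed acetal exchange with methanol frees the phenol; no base is present, so the phenol cannot close onto the chloride.

**Step 5**
Reactants: 8 (S)-1-(4-methoxyphenyl)ethan-1-ol; 9 butyl vinyl ether
Product: 10 (S)-1-[1-(ethenyloxy)ethyl]-4-methoxybenzene
Conditions: Pd(OCOCF3)2 (1 mol%), 4,7-diphenyl-1,10-phenanthroline (1 mol%), Et3N (cat.), 9 as solvent, 75 °C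
Reagents that add atoms: none
Why: Transfer vinylation (transetherification) of a secondary alcohol catalysed by divalent palladium; the C–O bond at the stereocentre is not broken, so the (S) configuration is kept.

**Step 6**
Reactants: 7 2-(2-chloroethyl)-6-methoxy-4-methylphenol; 10 (S)-1-[1-(ethenyloxy)ethyl]-4-methoxybenzene
Product: 12 1-(2-chloroethyl)-3,3-dimethoxy-7-[(1S)-1-(4-methoxyphenyl)ethoxy]-5-methylbicyclo[2.2.2]oct-5-en-2-one (C14 ether syn to the C15=C16 bridge), via o-quinone monoketal 11 (not isolated)
Conditions: PhI(OAc)2, MeOH, 10 (5 equiv, excess recovered), 0 °C → rt; chromatographic separation of the two endo adducts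
Reagents that add atoms: methanol, CO
Why: Oxidative dearomatisation to the masked o-benzoquinone and inverse-electron-demand Diels–Alder reaction with the enol ether: the CH2 terminus bonds to C12 and the oxygen-bearing carbon to C8, and the endo rule puts the C14 ether syn to the new C15=C16 bridge. This fixes C8, C12 and C14 relative to one another; the (S)-ether turns the two mirror-image modes of addition into diastereomers, and the one with the ring configuration of the target is separated and carried on.

**Step 7**
Reactants: 12 cycloadduct from step 6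
Product: 14 1-(2-chloroethyl)-7-[(1S)-1-(4-methoxyphenyl)ethoxy]-5-methylbicyclo[2.2.2]oct-5-en-2-one, via α-methoxy ketone 13 (not isolated)
Conditions: SmI2 (6 equiv), THF–MeOH, 0 °C → rt
Reagents that add atoms: none
Why: Reductive cleavage of α-alkoxy ketones by SmI2 removes both methoxy groups next to the C9 carbonyl and leaves C11H2; without HMPA the alkyl chloride, the benzylic ether and the hindered ketone are not reduced.

**Step 8**
Reactants: 14 demethoxylated ketone from step 7
Product: 15 1-(2-chloroethyl)-7-hydroxy-5-methylbicyclo[2.2.2]oct-5-en-2-one (14S hydroxyl syn to the C15=C16 bridge)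
Conditions: DDQ, CH2Cl2–pH 7 buffer, 0 °C → rt
Reagents that add atoms: none
Why: Oxidative cleavage of a p-methoxybenzyl-type ether (benzylic hydride abstraction, then hydrolysis of the oxocarbenium ion) frees the C14 alcohol without acid, which could rearrange the bicyclo[2.2.2]octene.

**Step 9**
Reactants: 15 hydroxy ketone from step 8
Product: 16 7-acetoxy-1-(2-chloroethyl)-5-methylbicyclo[2.2.2]oct-5-en-2-one
Conditions: Ac2O, DMAP (cat.), pyridine, CH2Cl2, rt
Reagents that add atoms: acetic anhydride, CC(=O)OC(C)=O
Why: DMAP-catalysed acylation installs the C14 acetate of the target, which also covers one face of the C15=C16 bridge for step 10.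

**Step 10**
Reactants: 16 keto acetate from step 9
Product: 18 7-acetoxy-1-(2-chloroethyl)-6-hydroxy-5-methylidenebicyclo[2.2.2]octan-2-one (C15 hydroxyl syn to the C9 bridge), via allylic hydroperoxide 17 (not isolated)
Conditions: O2, tetraphenylporphyrin (cat.), visible light (> 450 nm), CH2Cl2, 0 °C; then PPh3, rt
Reagents that add atoms: oxygen, O=O
Why: Schenck ene reaction: singlet oxygen bonds to C15 from the alkene face next to the C9 carbonyl bridge (the other face is covered by the C14 acetate) and takes a hydrogen from the C17 methyl, the only allylic hydrogen that can be moved (C8 has none, C12–H would give a bridgehead alkene); PPh3 then reduces the hydroperoxide. This sets C15 and the C16=C17 alkene, and the long-wavelength light is not absorbed by the β,γ-unsaturated ketone.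

**Step 11**
Reactants: 18 allylic alcohol from step 10
Product: 19 7-acetoxy-6-[(tert-butyldimethylsilyl)oxy]-1-(2-chloroethyl)-5-methylidenebicyclo[2.2.2]octan-2-one
Conditions: TBSOTf, 2,6-lutidine, CH2Cl2, −78 → 0 °C
Reagents that add atoms: tert-butyldimethylsilyl trifluoromethanesulfonate, CC(C)(C)[Si](C)(C)OS(=O)(=O)C(F)(F)F
Why: Silylation of a hindered secondary allylic alcohol with the silyl triflate; the low temperature and the weak base keep the C9 ketone from forming a silyl enol ether.

**Step 12**
Reactants: 19 silyl ether chloride from step 11; 20 pentane-2,4-dione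
Product: 22 3-{2-[7-acetoxy-6-[(tert-butyldimethylsilyl)oxy]-5-methylidene-2-oxobicyclo[2.2.2]octan-1-yl]ethyl}pentane-2,4-dione, via primary iodide 21 (not isolated)
Conditions: 20 (3 equiv), K2CO3, NaI (0.2 equiv), DMF, 70 °C
Reagents that add atoms: none
Why: Finkelstein exchange in the flask and C-alkylation of the diketone enolate by SN2 at primary C6 form the C5–C6 bond; K2CO3 is too weak to enolise the C9 ketone or to cleave the acetate.

**Step 13**
Reactants: 22 alkylated diketone from step 12
Product: 24 (2Z)-3-acetyl-5-[7-acetoxy-6-[(tert-butyldimethylsilyl)oxy]-5-methylidene-2-oxobicyclo[2.2.2]octan-1-yl]pent-2-en-2-yl trifluoromethanesulfonate, via lithium enolate 23 (not isolated)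
Conditions: LiN(SiMe3)2 (1.05 equiv), Et2O, −78 °C; then Tf2O, −78 → −20 °C
Reagents that add atoms: trifluoromethanesulfonic anhydride, O=S(=O)(OS(=O)(=O)C(F)(F)F)C(F)(F)F
Why: One equivalent of base removes only the β-diketone proton (far more acidic than those of the C9 ketone or the acetate), and O-sulfonylation of the lithium-chelated enolate gives the (Z)-enol triflate with OTf cis to the remaining acetyl group.

**Step 14**
Reactants: 24 (Z)-enol triflate from step 13; 25 tert-butyl 3-bromopropanoate
Product: 27 tert-butyl (4Z)-5-acetyl-7-[7-acetoxy-6-[(tert-butyldimethylsilyl)oxy]-5-methylidene-2-oxobicyclo[2.2.2]octan-1-yl]-4-methylhept-4-enoate, via alkylzinc bromide 26 (not isolated)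
Conditions: 25, Zn dust, LiCl, THF, 40 °C; then 24, Pd(dppf)Cl2 (5 mol%), THF, 40 °C
Reagents that add atoms: none
Why: Zinc insertion gives the homoenolate, and Negishi coupling with the β-triflyloxy enone forms C10–C1 with retention of alkene geometry (ester chain cis to acetyl, C10 methyl cis to C6); the organozinc tolerates the ketone, the acetate and the silyl ether.

**Step 15**
Reactants: 27 (Z)-enone keto ester from step 14
Product: 29 ring-B-closed hydroxy keto tert-butyl ester (9-hydroxy; 10-methyl axial; 5-acetyl equatorial), via samarium enolate 28 (not isolated)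
Conditions: SmI2 (3 equiv), HMPA (10 equiv), t-BuOH (2 equiv), THF, −78 → −20 °C
Reagents that add atoms: none
Why: SmI2–HMPA transfers an electron to the C9 ketone, the C9 ketyl adds to the β-carbon C10 of the (Z)-enone, a second electron gives samarium enolate 28 and t-BuOH protonates it at C5. The closest known reaction type is the SmI2-mediated intramolecular ketyl–olefin (ketone–enone) reductive cyclisation. Ring B (C5–C10) closes by 6-endo-trig radical addition through a chair transition state. C9 is set by facial control (C10 reaches the carbonyl from the side of the C13–C14 bridge, where only C14–H points in, because the C15 silyl ether covers the other face), C10 by the (Z) geometry of the alkene (the methyl group cis to C6 becomes axial, the ester chain equatorial), and C5 by protonation and equilibration to the equatorial acetyl group. The step needs C–C bond formation to outrun plain reduction of the enone or ketone and the alkene geometry to survive until the bond is made; the low temperature, HMPA-accelerated ketyl formation, the weak proton donor and the unreactive tert-butyl ester and acetate are chosen to secure this.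

**Step 16**
Reactants: 29 hydroxy keto tert-butyl ester from step 15
Product: 31 δ-lactone (C3–O–C9) bearing 5-acetyl, 14-acetoxy, 15-silyloxy and 16-methylidene groups, via hydroxy acid 30 (not isolated)
Conditions: CF3CO2H–CH2Cl2 (1:4), 0 °C
Reagents that add atoms: none
Why: Acidolysis of the tert-butyl ester (loss of isobutene) and acid-catalysed lactonisation onto the tertiary C9 alcohol close the six-membered lactone; short anhydrous exposure at 0 °C is chosen so that the hindered silyl ether, the acetate and the C16=C17 alkene (deactivated by the adjacent silyloxy group) survive.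

**Step 17**
Reactants: 31 keto lactone from step 16
Product: 32 isopropenyl lactone (C4=CH2) with 14-acetoxy and 15-silyloxy groups
Conditions: Ph3PCH3Br, KOtBu, THF, 0 °C → rt
Reagents that add atoms: methyltriphenylphosphonium bromide, C[P+](c1ccccc1)(c1ccccc1)c1ccccc1.[Br-]
Why: Wittig methylenation of the methyl ketone by the non-stabilised ylide, which does not attack the lactone or the acetate; C5 already carries its substituent in the more stable equatorial position, so the basic reagent cannot scramble it.

**Step 18**
Reactants: 32 silyl ether from step 17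
Product: 33 15-hydroxy compound (crotobarin with a C15 carbinol, hydroxyl syn to the C9 bridge)
Conditions: Bu4NF, AcOH, THF, rt
Reagents that add atoms: none
Why: Fluoride cleavage of the silyl ether; acetic acid buffers the alkoxide so that the C14 acetate neither migrates nor hydrolyses.

**Step 19**
Reactants: 33 allylic alcohol from step 18
Product: 34 crotobarin
Conditions: Dess–Martin periodinane, CH2Cl2, 0 °C → rt
Reagents that add atoms: none
Why: Dess–Martin oxidation of the secondary allylic alcohol gives the α-methylene ketone under neutral conditions, so no nucleophile can add to the new enone; the C15 stereocentre, which had served its purpose in step 15, is removed.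

**Compound list**
1 | 2-methoxy-4-methylphenol (creosol) | COc1cc(C)ccc1O | starting material
2 | 2-methoxy-1-(methoxymethoxy)-4-methylbenzene | COCOc1ccc(C)cc1OC | intermediate
3 | oxirane | C1CO1 | starting material
4 | [3-methoxy-2-(methoxymethoxy)-5-methylphenyl]lithium | [Li]c1cc(C)cc(OC)c1OCOC | intermediate
5 | 2-[3-methoxy-2-(methoxymethoxy)-5-methylphenyl]ethan-1-ol | COCOc1c(CCO)cc(C)cc1OC | intermediate
6 | 1-(2-chloroethyl)-3-methoxy-2-(methoxymethoxy)-5-methylbenzene | COCOc1c(CCCl)cc(C)cc1OC | intermediate
7 | 2-(2-chloroethyl)-6-methoxy-4-methylphenol | COc1cc(C)cc(CCCl)c1O | intermediate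
8 | (S)-1-(4-methoxyphenyl)ethan-1-ol | C[C@H](O)c1ccc(OC)cc1 | starting material
9 | butyl vinyl ether | C=COCCCC | starting material
10 | (S)-1-[1-(ethenyloxy)ethyl]-4-methoxybenzene | C=CO[C@@H](C)c1ccc(OC)cc1 | intermediate
11 | 2-(2-chloroethyl)-6,6-dimethoxy-4-methylcyclohexa-2,4-dien-1-one (o-quinone monoketal) | COC1(OC)C=C(C)C=C(CCCl)C1=O | intermediate
12 | 1-(2-chloroethyl)-3,3-dimethoxy-7-[(1S)-1-(4-methoxyphenyl)ethoxy]-5-methylbicyclo[2.2.2]oct-5-en-2-one; C8 chloroethyl, C9 ketone, C11 ketal, 14S ether syn to the C15=C16 bridge | CC1=C[C@]2(CCCl)C(=O)C(OC)(OC)[C@H]1C[C@@H]2O[C@@H](C)c1ccc(OC)cc1 | intermediate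
13 | α-methoxy ketone (one C11 methoxy group left, C11 epimers) | CC1=C[C@]2(CCCl)C(=O)C(OC)[C@H]1C[C@@H]2O[C@@H](C)c1ccc(OC)cc1 | intermediate
14 | 1-(2-chloroethyl)-7-[(1S)-1-(4-methoxyphenyl)ethoxy]-5-methylbicyclo[2.2.2]oct-5-en-2-one; 14S ether syn to the C15=C16 bridge | CC1=C[C@]2(CCCl)C(=O)C[C@H]1C[C@@H]2O[C@@H](C)c1ccc(OC)cc1 | intermediate
15 | 1-(2-chloroethyl)-7-hydroxy-5-methylbicyclo[2.2.2]oct-5-en-2-one; 14S hydroxyl syn to the C15=C16 bridge | CC1=C[C@]2(CCCl)C(=O)C[C@H]1C[C@@H]2O | intermediate
16 | 7-acetoxy-1-(2-chloroethyl)-5-methylbicyclo[2.2.2]oct-5-en-2-one; 14S acetate syn to the C15=C16 bridge | CC1=C[C@]2(CCCl)C(=O)C[C@H]1C[C@@H]2OC(C)=O | intermediate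
17 | 7-acetoxy-1-(2-chloroethyl)-6-hydroperoxy-5-methylidenebicyclo[2.2.2]octan-2-one; C15 hydroperoxide syn to the C9 bridge | C=C1[C@H](OO)[C@]2(CCCl)C(=O)C[C@H]1C[C@@H]2OC(C)=O | intermediate
18 | 7-acetoxy-1-(2-chloroethyl)-6-hydroxy-5-methylidenebicyclo[2.2.2]octan-2-one; C15 hydroxyl syn to the C9 bridge, C14 acetate syn to the C15–C16 bridge | C=C1[C@H](O)[C@]2(CCCl)C(=O)C[C@H]1C[C@@H]2OC(C)=O | intermediate
19 | 7-acetoxy-6-[(tert-butyldimethylsilyl)oxy]-1-(2-chloroethyl)-5-methylidenebicyclo[2.2.2]octan-2-one | C=C1[C@H](O[Si](C)(C)C(C)(C)C)[C@]2(CCCl)C(=O)C[C@H]1C[C@@H]2OC(C)=O | intermediate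
20 | pentane-2,4-dione | CC(=O)CC(C)=O | starting material
21 | 7-acetoxy-6-[(tert-butyldimethylsilyl)oxy]-1-(2-iodoethyl)-5-methylidenebicyclo[2.2.2]octan-2-one | C=C1[C@H](O[Si](C)(C)C(C)(C)C)[C@]2(CCI)C(=O)C[C@H]1C[C@@H]2OC(C)=O | intermediate
22 | 3-{2-[7-acetoxy-6-[(tert-butyldimethylsilyl)oxy]-5-methylidene-2-oxobicyclo[2.2.2]octan-1-yl]ethyl}pentane-2,4-dione | C=C1[C@H](O[Si](C)(C)C(C)(C)C)[C@]2(CCC(C(C)=O)C(C)=O)C(=O)C[C@H]1C[C@@H]2OC(C)=O | intermediate
23 | lithium (Z)-enolate of 22 (chelated) | C=C1[C@H](O[Si](C)(C)C(C)(C)C)[C@]2(CC/C(C(C)=O)=C(\C)O[Li])C(=O)C[C@H]1C[C@@H]2OC(C)=O | intermediate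
24 | (2Z)-3-acetyl-5-[7-acetoxy-6-[(tert-butyldimethylsilyl)oxy]-5-methylidene-2-oxobicyclo[2.2.2]octan-1-yl]pent-2-en-2-yl trifluoromethanesulfonate | C=C1[C@H](O[Si](C)(C)C(C)(C)C)[C@]2(CC/C(C(C)=O)=C(\C)OS(=O)(=O)C(F)(F)F)C(=O)C[C@H]1C[C@@H]2OC(C)=O | intermediate
25 | tert-butyl 3-bromopropanoate | CC(C)(C)OC(=O)CCBr | starting material
26 | (3-tert-butoxy-3-oxopropyl)zinc bromide | CC(C)(C)OC(=O)CC[Zn]Br | intermediate
27 | tert-butyl (4Z)-5-acetyl-7-[7-acetoxy-6-[(tert-butyldimethylsilyl)oxy]-5-methylidene-2-oxobicyclo[2.2.2]octan-1-yl]-4-methylhept-4-enoate (key-step precursor; C9 ketone, C14 acetate, C15 silyl ether syn to the C9 bridge, C16 methylidene) | C=C1[C@H](O[Si](C)(C)C(C)(C)C)[C@]2(CC/C(C(C)=O)=C(\C)CCC(=O)OC(C)(C)C)C(=O)C[C@H]1C[C@@H]2OC(C)=O | intermediate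
28 | cyclised samarium alkoxide enolate (C9–O–SmI2, C4 enolate) | C=C1[C@H](O[Si](C)(C)C(C)(C)C)[C@]23CCC(=C(C)O[Sm](I)I)[C@](C)(CCC(=O)OC(C)(C)C)[C@@]2(O[Sm](I)I)C[C@H]1C[C@@H]3OC(C)=O | intermediate
29 | ring-B-closed hydroxy keto tert-butyl ester (9-hydroxy, 10-methyl, 10-(2-tert-butoxycarbonylethyl), 5-acetyl, 14-acetoxy, 15-silyloxy, 16-methylidene) | C=C1[C@H](O[Si](C)(C)C(C)(C)C)[C@]23CC[C@@H](C(C)=O)[C@](C)(CCC(=O)OC(C)(C)C)[C@@]2(O)C[C@H]1C[C@@H]3OC(C)=O | intermediate
30 | hydroxy acid corresponding to 29 | C=C1[C@H](O[Si](C)(C)C(C)(C)C)[C@]23CC[C@@H](C(C)=O)[C@](C)(CCC(=O)O)[C@@]2(O)C[C@H]1C[C@@H]3OC(C)=O | intermediate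
31 | δ-lactone (C3–O–C9) with 5-acetyl, 14-acetoxy, 15-silyloxy and 16-methylidene groups | C=C1[C@H](O[Si](C)(C)C(C)(C)C)[C@]23CC[C@@H](C(C)=O)[C@]4(C)CCC(=O)O[C@@]42C[C@H]1C[C@@H]3OC(C)=O | intermediate
32 | isopropenyl lactone (C4=CH2) with 14-acetoxy and 15-silyloxy groups | C=C1[C@H](O[Si](C)(C)C(C)(C)C)[C@]23CC[C@@H](C(=C)C)[C@]4(C)CCC(=O)O[C@@]42C[C@H]1C[C@@H]3OC(C)=O | intermediate
33 | 15-hydroxy compound (C15 carbinol of crotobarin, hydroxyl syn to the C9 bridge) | C=C1[C@H](O)[C@]23CC[C@@H](C(=C)C)[C@]4(C)CCC(=O)O[C@@]42C[C@H]1C[C@@H]3OC(C)=O | intermediate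
34 | crotobarin | C=C1C(=O)[C@]23CC[C@@H](C(=C)C)[C@]4(C)CCC(=O)O[C@@]42C[C@H]1C[C@@H]3OC(C)=O | target

**Step count**
Total: 19 steps. Longest linear sequence: 18 steps (steps 1–4 and 6–19, from creosol); step 5 is a one-step side branch.

**Steps most likely to fail**

Step 6. The stereocentre of the vinyl ether is remote from the reacting carbons and may give little facial discrimination, so the two endo adducts could form side by side and co-elute; the acid-sensitive vinyl ether may also be lost to methanol addition before it is trapped. The fallback sets out from 7 (with 10) and comes back at 15. The cycloaddition is run as before but the mixture of 12 and the diastereomeric cycloadduct F1 is carried on unseparated. SmI2 takes F1 through its α-methoxy ketone F2 to the demethoxylated ketone F3 alongside 14. DDQ then removes the auxiliary from both, giving 15 together with the enantiomeric alcohol F4. Absolute control is now enzymatic: Burkholderia cepacia lipase with vinyl acetate in tert-butyl methyl ether acylates secondary alcohols of the shape of F4 (14R; large group C8, medium group C13) and converts it into the enantiomeric acetate F5. The slow-reacting 14S alcohol 15 is recovered after somewhat more than half conversion and enters step 9.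

Step 15. The enone may take up the electron first and simply be protonated (conjugate reduction), the C9 ketone may be reduced to the alcohol, or a long-lived enone radical anion may rotate about C5–C10 and lose the C10 configuration; bond formation between two fully substituted carbons is slow enough for these paths to compete. The fallback sets out from 27 and comes back at 29, and makes no compound outside the list (F0). It reverses the roles of the partners by a titanocene-catalysed reductive umpolung: Cp2TiCl2 (10 mol%), Zn, Me3SiCl and 2,4,6-collidinium chloride in THF generate trivalent titanium, which reduces the enone to a titanium-bound enolate radical. Its β-carbon C10 adds to the C9 carbonyl, silylation of the alkoxide releases the catalyst, and a mild acidic work-up gives 29.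

Step 10. Singlet oxygen may attack the alkene face next to the acetate bridge (wrong C15 epimer), the ene reaction may be slow enough for sensitiser bleaching to dominate, or stray short-wavelength light may trigger a 1,3-acyl shift of the β,γ-unsaturated ketone. The fallback sets out from 16 and comes back at 18, and needs no light. Dimethyldioxirane (acetone, 0 °C) epoxidises the C15=C16 bond on the same open face to give the epoxide F6. Cp2TiCl (trivalent titanium, from Cp2TiCl2 and Mn in THF) opens F6 homolytically at the tertiary C16, and loss of a hydrogen atom from the C17 methyl to a second equivalent of the titanium reagent gives the exocyclic alkene and, after aqueous work-up, allylic alcohol 18.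

**Further compounds**
F1 | step 6 | diastereomeric cycloadduct (mirror-image bicycle, same (S)-ether) | CC1=C[C@@]2(CCCl)C(=O)C(OC)(OC)[C@@H]1C[C@H]2O[C@@H](C)c1ccc(OC)cc1
F2 | step 6 | α-methoxy ketone of the diastereomeric series (C11 epimers) | CC1=C[C@@]2(CCCl)C(=O)C(OC)[C@@H]1C[C@H]2O[C@@H](C)c1ccc(OC)cc1
F3 | step 6 | demethoxylated ketone of the diastereomeric series | CC1=C[C@@]2(CCCl)C(=O)C[C@@H]1C[C@H]2O[C@@H](C)c1ccc(OC)cc1
F4 | step 6 | enantiomer of alcohol 15 | CC1=C[C@@]2(CCCl)C(=O)C[C@@H]1C[C@H]2O
F5 | step 6 | enantiomer of acetate 16 | CC1=C[C@@]2(CCCl)C(=O)C[C@@H]1C[C@H]2OC(C)=O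
F0 | step 15 | none | none
F6 | step 10 | 15,16-epoxide of 16 (oxygen syn to the C9 bridge) | C[C@@]12O[C@@H]1[C@]3(CCCl)C(=O)C[C@H]2C[C@@H]3OC(C)=O
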